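**Retrosynthetic overview**

1. Agrimol C (19) ⇐ Friedel–Crafts butyrylation at C5′ of both side rings ⇐ heptaphenol 18 ⇐ hydrogenolysis of tetrabenzyl ether 17.
2. The strategy rests on ring B (C1 butyryl, C2/C4/C6 hydroxyls, C3/C5 each carrying an ArCH2 arm), which is the folded form of a 3,5,7-trioxodecanoate chain. Cutting ring bond C1–C2 gives linear triketo ester 15 (chain C6 = ring C1, ester carbon = ring C2, arms already on chain C2 and C4).
3. 15 ⇐ C4–C5 acylation of the α,γ-dianion of β-keto ester 9 with the ketal-masked 3-oxohexanoyl Weinreb amide 12 (from methyl 3-oxohexanoate 10).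
4. 9 ⇐ Claisen self-condensation of 3-arylpropanoate 8 (forms C2–C3), made from aldehyde 5 by olefination and reduction, so no labile 2,4,6-trioxygenated benzyl halide is needed; 5 ⇐ 2-methylphloroglucinol 1.
5. Ring order: both side rings are bought as 1; ring B is the only ring formed, in step 11.

Key step: step 11

Remark: the target has no stereocentre, so chain C2 and C4 in 9, 14 and 15 are carried as epimer and enol mixtures; both become sp2 ring carbons in step 11. Side-ring locants are C1′ (bridge carbon) to C6′.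

**Route**

Step 1
Reactants: 1 2-methylbenzene-1,3,5-triol
Product: 3 2,4,6-trihydroxy-3-methylbenzaldehyde, via aryl iminium chloride 2 (not isolated)
Conditions: POCl3 (1.1 equiv), DMF, EtOAc, 0 °C → rt; then H2O, 60 °C
Reagents that add atoms: N,N-dimethylformamide CN(C)C=O; water O
Why: Vilsmeier–Haack formylation, in which the chloroiminium ion attacks one of the two equivalent free ring carbons of the symmetric triol and hydrolysis of iminium salt 2 releases the aldehyde, so only one regioisomer can form.

Step 2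
Reactants: 3 2,4,6-trihydroxy-3-methylbenzaldehyde
Product: 4 2,6-dihydroxy-4-methoxy-3-methylbenzaldehyde
Conditions: Me2SO4 (1.0 equiv), K2CO3 (1.1 equiv), acetone, 0 °C → rt
Reagents that add atoms: dimethyl sulfate COS(=O)(=O)OC
Why: Selective Williamson O-methylation, since the 4-OH para to the formyl group is the most acidic hydroxyl and is not chelated to the carbonyl, so one equivalent of the hard electrophile should methylate it first.

Step 3
Reactants: 4 2,6-dihydroxy-4-methoxy-3-methylbenzaldehyde
Product: 5 2,6-bis(benzyloxy)-4-methoxy-3-methylbenzaldehyde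
Conditions: BnBr (2.5 equiv), K2CO3, n-Bu4NI (cat.), DMF, 70 °C
Reagents that add atoms: benzyl bromide BrCc1ccccc1
Why: Williamson benzylation of the two chelated ortho hydroxyls under forcing carbonate conditions, where the dipolar aprotic solvent favours O- over C-alkylation.

Step 4
Reactants: 5 2,6-bis(benzyloxy)-4-methoxy-3-methylbenzaldehyde; 6 trimethyl phosphonoacetate
Product: 7 methyl (E)-3-[2,6-bis(benzyloxy)-4-methoxy-3-methylphenyl]prop-2-enoate
Conditions: NaH, THF, 0 → 60 °C
Reagents that add atoms: none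
Why: Horner–Wadsworth–Emmons olefination of the hindered, non-enolisable aldehyde should give the E-cinnamate, whose geometry is irrelevant because the alkene is reduced next.

Step 5
Reactants: 7 methyl (E)-3-[2,6-bis(benzyloxy)-4-methoxy-3-methylphenyl]prop-2-enoate
Product: 8 methyl 3-[2,6-bis(benzyloxy)-4-methoxy-3-methylphenyl]propanoate
Conditions: NiCl2·6H2O (0.3 equiv), NaBH4, MeOH–THF, 0 °C → rt
Reagents that add atoms: none
Why: Nickel boride conjugate reduction saturates the cinnamate C=C without hydrogenolysis of the aryl benzyl ethers or reduction of the ester.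

Step 6
Reactants: 8 methyl 3-[2,6-bis(benzyloxy)-4-methoxy-3-methylphenyl]propanoate (two molecules)
Product: 9 methyl 5-[2,6-bis(benzyloxy)-4-methoxy-3-methylphenyl]-2-{[2,6-bis(benzyloxy)-4-methoxy-3-methylphenyl]methyl}-3-oxopentanoate (racemic)
Conditions: NaH (0.6 equiv per ester), MeOH (cat.), toluene, 90 °C; then AcOH
Reagents that add atoms: none
Why: Claisen self-condensation, in which the enolate of one ester acylates a second molecule and deprotonation of the β-keto ester product drives the equilibrium, lays down chain C1–C4 with both arylmethyl arms in place; the C2 centre is racemic and is destroyed later.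

Step 7
Reactants: 10 methyl 3-oxohexanoate
Product: 11 methyl 2-(2-propyl-1,3-dioxolan-2-yl)acetate
Conditions: HOCH2CH2OH, TsOH·H2O (cat.), toluene, reflux, Dean–Stark
Reagents that add atoms: ethylene glycol OCCO
Why: Acid-catalysed ketalisation with azeotropic water removal masks the ketone, so the acyl donor has no 1,3-dicarbonyl C–H acid that would quench the dianion in step 9.

Step 8
Reactants: 11 methyl 2-(2-propyl-1,3-dioxolan-2-yl)acetate
Product: 12 N-methoxy-N-methyl-2-(2-propyl-1,3-dioxolan-2-yl)acetamide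
Conditions: MeNH(OMe)·HCl, i-PrMgCl, THF, −20 → 0 °C
Reagents that add atoms: N,O-dimethylhydroxylamine hydrochloride CNOC.Cl
Why: Aminolysis of the ester by the magnesium amide of N,O-dimethylhydroxylamine (Weinreb amide formation) gives an acyl donor that stops at mono-addition.

Step 9
Reactants: 9 methyl 5-[2,6-bis(benzyloxy)-4-methoxy-3-methylphenyl]-2-{[2,6-bis(benzyloxy)-4-methoxy-3-methylphenyl]methyl}-3-oxopentanoate; 12 N-methoxy-N-methyl-2-(2-propyl-1,3-dioxolan-2-yl)acetamide
Product: 14 methyl 2,4-bis{[2,6-bis(benzyloxy)-4-methoxy-3-methylphenyl]methyl}-3,5-dioxo-6-(2-propyl-1,3-dioxolan-2-yl)hexanoate, via dilithium dienolate 13 (not isolated)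
Conditions: LiN(i-Pr)2 (LDA, 2.3 equiv), THF, −78 → 0 °C; then 12, −78 → −20 °C; aq. NH4Cl
Reagents that add atoms: none
Why: β-Keto ester α,γ-dianion acylation, in which LDA removes the C2 proton and then a C4 proton (the only other α-position of the ketone) and the more basic C4 carbanion of 13 attacks the Weinreb amide, whose chelated tetrahedral adduct releases the 3,5-diketone only on quench; C4 forms as an epimer mixture that is destroyed later.

Step 10
Reactants: 14 methyl 2,4-bis{[2,6-bis(benzyloxy)-4-methoxy-3-methylphenyl]methyl}-3,5-dioxo-6-(2-propyl-1,3-dioxolan-2-yl)hexanoate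
Product: 15 methyl 2,4-bis{[2,6-bis(benzyloxy)-4-methoxy-3-methylphenyl]methyl}-3,5,7-trioxodecanoate
Conditions: 1 M HCl, THF, rt
Reagents that add atoms: water O
Why: Aqueous acid hydrolysis of the dioxolane, assisted by enolisation of the neighbouring C5 ketone, unveils the C7 ketone while benzyl ethers, methyl ether and methyl ester are stable.

Step 11
Reactants: 15 methyl 2,4-bis{[2,6-bis(benzyloxy)-4-methoxy-3-methylphenyl]methyl}-3,5,7-trioxodecanoate
Product: 17 1-(3,5-bis{[2,6-bis(benzyloxy)-4-methoxy-3-methylphenyl]methyl}-2,4,6-trihydroxyphenyl)butan-1-one, via acylcyclohexanetrione 16 (not isolated)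
Conditions: Mg(OMe)2 (8 equiv), MeOH–THF, reflux, Ar; then cold 1 M HCl
Reagents that add atoms: none
Why: Mg(OMe)2 turns the C5/C7 β-diketone of 15 into its magnesium chelate, whose central carbon (chain C6, future ring C1) adds to the ester carbonyl (chain C1, future ring C2), and loss of methoxide gives triketone 16, which enolises at once to the aromatic phloroglucinol 17. The closest known reaction type is the magnesium methoxide-mediated Claisen cyclisation of 3,5,7-triketo esters and of the derived pyranones to acylphloroglucinols. Ring B closes in a 6-exo-trig mode, the attacked C=O lying outside the forming six-membered ring. No new stereocentre is formed, and the epimeric centres at chain C2 and C4 become the sp2 ring carbons C3 and C5. The step needs Claisen closure to win over aldol closure (chain C2 onto the C7 ketone) and over lactonisation to a 4-hydroxypyran-2-one: magnesium holds the diketone enolate and the ester together, the aldol adduct would carry a quaternary C2 that cannot dehydrate to an arene and so reverts, and any pyranone is reopened by methoxide, so irreversible aromatisation should drain all equilibria toward 17. Since both arms and the butyryl group are fixed on the chain beforehand, the substitution pattern of the hexasubstituted ring is unambiguous.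

Step 12
Reactants: 17 1-(3,5-bis{[2,6-bis(benzyloxy)-4-methoxy-3-methylphenyl]methyl}-2,4,6-trihydroxyphenyl)butan-1-one
Product: 18 1-{3,5-bis[(2,6-dihydroxy-4-methoxy-3-methylphenyl)methyl]-2,4,6-trihydroxyphenyl}butan-1-one
Conditions: H2 (1 atm), 10% Pd/C, EtOAc–MeOH, rt
Reagents that add atoms: none
Why: Catalytic hydrogenolysis cleaves the four aryl benzyl ethers under neutral conditions, sparing the acid-labile diarylmethane bridges and the hydrogen-bonded aryl ketone.

Step 13
Reactants: 18 1-{3,5-bis[(2,6-dihydroxy-4-methoxy-3-methylphenyl)methyl]-2,4,6-trihydroxyphenyl}butan-1-one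
Product: 19 agrimol C, 1-{3,5-bis[(3-butanoyl-2,6-dihydroxy-4-methoxy-5-methylphenyl)methyl]-2,4,6-trihydroxyphenyl}butan-1-one
Conditions: n-PrCOCl (2.5 equiv), AlCl3 (excess), PhNO2–CH2Cl2, 0 °C → rt; then ice/1 M HCl
Reagents that add atoms: butanoyl chloride CCCC(=O)Cl
Why: Friedel–Crafts acylation can only enter at C5′, the single unsubstituted aromatic carbon of each side ring (activated by the ortho hydroxyl and ortho methoxy groups), because ring B is fully substituted and deactivated by its butyryl group; any O-butyrate should be cleaved on work-up or by brief K2CO3/MeOH treatment.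

**Compound list**

1 | 2-methylbenzene-1,3,5-triol (2-methylphloroglucinol) | Cc1c(O)cc(O)cc1O | starting material
2 | [(2,4,6-trihydroxy-3-methylphenyl)methylidene]dimethylammonium chloride (not isolated) | C[N+](C)=Cc1c(O)c(C)c(O)cc1O.[Cl-] | intermediate
3 | 2,4,6-trihydroxy-3-methylbenzaldehyde | O=Cc1c(O)c(C)c(O)cc1O | intermediate
4 | 2,6-dihydroxy-4-methoxy-3-methylbenzaldehyde | O=Cc1c(O)c(C)c(OC)cc1O | intermediate
5 | 2,6-bis(benzyloxy)-4-methoxy-3-methylbenzaldehyde | O=Cc1c(OCc2ccccc2)c(C)c(OC)cc1OCc1ccccc1 | intermediate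
6 | trimethyl phosphonoacetate | COC(=O)CP(=O)(OC)OC | starting material
7 | methyl (E)-3-[2,6-bis(benzyloxy)-4-methoxy-3-methylphenyl]prop-2-enoate | COC(=O)/C=C/c1c(OCc2ccccc2)c(C)c(OC)cc1OCc1ccccc1 | intermediate
8 | methyl 3-[2,6-bis(benzyloxy)-4-methoxy-3-methylphenyl]propanoate | COC(=O)CCc1c(OCc2ccccc2)c(C)c(OC)cc1OCc1ccccc1 | intermediate
9 | methyl 5-[2,6-bis(benzyloxy)-4-methoxy-3-methylphenyl]-2-{[2,6-bis(benzyloxy)-4-methoxy-3-methylphenyl]methyl}-3-oxopentanoate (racemic) | COC(=O)C(Cc1c(OCc2ccccc2)c(C)c(OC)cc1OCc1ccccc1)C(=O)CCc1c(OCc2ccccc2)c(C)c(OC)cc1OCc1ccccc1 | intermediate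
10 | methyl 3-oxohexanoate | CCCC(=O)CC(=O)OC | starting material
11 | methyl 2-(2-propyl-1,3-dioxolan-2-yl)acetate | CCCC1(CC(=O)OC)OCCO1 | intermediate
12 | N-methoxy-N-methyl-2-(2-propyl-1,3-dioxolan-2-yl)acetamide | CCCC1(CC(=O)N(C)OC)OCCO1 | intermediate
13 | dilithium α,γ-dienolate of 9 (not isolated) | [Li+].[Li+].COC([O-])=C(Cc1c(OCc2ccccc2)c(C)c(OC)cc1OCc1ccccc1)C([O-])=CCc1c(OCc2ccccc2)c(C)c(OC)cc1OCc1ccccc1 | intermediate
14 | methyl 2,4-bis{[2,6-bis(benzyloxy)-4-methoxy-3-methylphenyl]methyl}-3,5-dioxo-6-(2-propyl-1,3-dioxolan-2-yl)hexanoate (epimer and enol mixture) | COC(=O)C(Cc1c(OCc2ccccc2)c(C)c(OC)cc1OCc1ccccc1)C(=O)C(Cc1c(OCc2ccccc2)c(C)c(OC)cc1OCc1ccccc1)C(=O)CC1(CCC)OCCO1 | intermediate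
15 | methyl 2,4-bis{[2,6-bis(benzyloxy)-4-methoxy-3-methylphenyl]methyl}-3,5,7-trioxodecanoate (epimer and enol mixture) | COC(=O)C(Cc1c(OCc2ccccc2)c(C)c(OC)cc1OCc1ccccc1)C(=O)C(Cc1c(OCc2ccccc2)c(C)c(OC)cc1OCc1ccccc1)C(=O)CC(=O)CCC | intermediate
16 | 2-butanoyl-4,6-bis{[2,6-bis(benzyloxy)-4-methoxy-3-methylphenyl]methyl}cyclohexane-1,3,5-trione (not isolated, configuration undefined) | CCCC(=O)C1C(=O)C(Cc2c(OCc3ccccc3)c(C)c(OC)cc2OCc2ccccc2)C(=O)C(Cc2c(OCc3ccccc3)c(C)c(OC)cc2OCc2ccccc2)C1=O | intermediate
17 | 1-(3,5-bis{[2,6-bis(benzyloxy)-4-methoxy-3-methylphenyl]methyl}-2,4,6-trihydroxyphenyl)butan-1-one | CCCC(=O)c1c(O)c(Cc2c(OCc3ccccc3)c(C)c(OC)cc2OCc2ccccc2)c(O)c(Cc2c(OCc3ccccc3)c(C)c(OC)cc2OCc2ccccc2)c1O | intermediate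
18 | 1-{3,5-bis[(2,6-dihydroxy-4-methoxy-3-methylphenyl)methyl]-2,4,6-trihydroxyphenyl}butan-1-one | CCCC(=O)c1c(O)c(Cc2c(O)c(C)c(OC)cc2O)c(O)c(Cc2c(O)c(C)c(OC)cc2O)c1O | intermediate
19 | agrimol C | CCCC(=O)c1c(O)c(Cc2c(O)c(C)c(OC)c(C(=O)CCC)c2O)c(O)c(Cc2c(O)c(C)c(OC)c(C(=O)CCC)c2O)c1O | target

**Step count**

Total: 13 steps. Longest linear sequence: 11 steps (steps 1–6, then 9–13).

**Steps most likely to fail**

Step 11 (key Claisen cyclisation). Methoxide may cleave the 2,4-disubstituted β-dicarbonyl units by retro-Claisen fragmentation, or the chain may stall at the pyranone or aldol stage because the ester next to the arm-bearing C2 is hindered. The fallback abandons the chain cyclisation and builds the same product by Friedel–Crafts benzylation. It sets out from 5: NaBH4 in MeOH reduces the aldehyde to [2,6-bis(benzyloxy)-4-methoxy-3-methylphenyl]methanol F1. Two equivalents of F1 are then added slowly to commercial 1-(2,4,6-trihydroxyphenyl)butan-1-one F2 with catalytic Sc(OTf)3 in MeNO2 at 0 °C, so that the stabilised benzylic cation alkylates the two free ring carbons of F2. This comes back to the route at 17.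

Step 9 (dianion acylation). The hindered secondary C4 carbanion may deprotonate the Weinreb amide at its α-CH2 (with β-elimination opening the dioxolane) instead of adding to it, returning 9. The fallback replaces acylation by aldol addition and oxidation. It sets out from 12, which LiAlH4 in THF at −78 °C reduces to 2-(2-propyl-1,3-dioxolan-2-yl)acetaldehyde F3. Dianion 13, generated from 9 as in step 9, adds to F3 at −78 °C to give methyl 2,4-bis{[2,6-bis(benzyloxy)-4-methoxy-3-methylphenyl]methyl}-5-hydroxy-3-oxo-6-(2-propyl-1,3-dioxolan-2-yl)hexanoate F4. Dess–Martin periodinane in CH2Cl2 oxidises the secondary alcohol of F4, which comes back to the route at 14.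

Step 13 (final butyrylation). The Lewis acid may heterolyse the aryl–CH2 bonds of the electron-rich polyphenol (retro-Friedel–Crafts scrambling of the bridges), cleave the 4′-methyl ether next to the new ketone, or leave the acylation incomplete. The fallback reverses the order of the last two operations. It sets out from 17, which is acylated at both C5′ positions with butanoic acid and trifluoroacetic anhydride in CH2Cl2 (0 °C → rt, mixed-anhydride acylation without a metal Lewis acid), followed by K2CO3/MeOH to cleave phenolic esters. This gives 1-(3,5-bis{[2,6-bis(benzyloxy)-3-butanoyl-4-methoxy-5-methylphenyl]methyl}-2,4,6-trihydroxyphenyl)butan-1-one F5. Hydrogenolysis of F5 (H2, 10% Pd/C, EtOAc) then comes back to the route at 19.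

**Further compounds**

F1 | step 11 | [2,6-bis(benzyloxy)-4-methoxy-3-methylphenyl]methanol | OCc1c(OCc2ccccc2)c(C)c(OC)cc1OCc1ccccc1
F2 | step 11 | 1-(2,4,6-trihydroxyphenyl)butan-1-one (purchased coupling partner) | CCCC(=O)c1c(O)cc(O)cc1O
F3 | step 9 | 2-(2-propyl-1,3-dioxolan-2-yl)acetaldehyde | CCCC1(CC=O)OCCO1
F4 | step 9 | methyl 2,4-bis{[2,6-bis(benzyloxy)-4-methoxy-3-methylphenyl]methyl}-5-hydroxy-3-oxo-6-(2-propyl-1,3-dioxolan-2-yl)hexanoate | COC(=O)C(Cc1c(OCc2ccccc2)c(C)c(OC)cc1OCc1ccccc1)C(=O)C(Cc1c(OCc2ccccc2)c(C)c(OC)cc1OCc1ccccc1)C(O)CC1(CCC)OCCO1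
F5 | step 13 | 1-(3,5-bis{[2,6-bis(benzyloxy)-3-butanoyl-4-methoxy-5-methylphenyl]methyl}-2,4,6-trihydroxyphenyl)butan-1-one | CCCC(=O)c1c(O)c(Cc2c(OCc3ccccc3)c(C)c(OC)c(C(=O)CCC)c2OCc2ccccc2)c(O)c(Cc2c(OCc3ccccc3)c(C)c(OC)c(C(=O)CCC)c2OCc2ccccc2)c1O
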